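Ring B is read as a trans-3-aryl-2-(oxymethyl)indan-1-one enlarged by one carbon. C4, the unsubstituted CH between ring-A carbon C4a and formyl-bearing C3, is disconnected so that C3 becomes the indanone carbonyl carbon bonded directly to C4a. A Lewis-acid-promoted trimethylsilyldiazomethane homologation with 1,2-aryl shift then forms C3–C4 and C4–C4a in one operation and expands the five-membered ring into ring B as a 2-tetralone, leaving the trans C1/C2 pair untouched. The precursor is the (2S,3S)-indanone bearing the guaiacyl group at the future C1, a TBS-protected C9 hydroxymethyl at the future C2 and TIPS ethers on both phenols, made by asymmetric rhodium-catalysed aryl addition to an indenone and anti hydroxymethylation.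

Key step: step 12

Remark: "C1–C8a" and "C9" (the oxymethyl carbon) are the locants of the target's dihydronaphthalene; indanone and tetralone names carry their own IUPAC locants.
Assumption: the facial preference of the (S)-BINAP–rhodium catalyst on indenone 11 is taken to follow that on 2-cyclopentenone (giving 3S); should the indenone respond oppositely, (R)-BINAP is used.

Step 1
Reactants: 1 2,3-dihydroxybenzaldehyde
Product: 4 3-(benzyloxy)-2-methoxybenzaldehyde, via disodium 3-formylbenzene-1,2-diolate 2 (not isolated), via sodium 2-(benzyloxy)-6-formylphenolate 3 (not isolated)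
Conditions: NaH (2.2 equiv), DMSO, rt; BnBr (1.0 equiv), rt; then MeI (1.5 equiv), rt
Reagents that add atoms: benzyl bromide BrCc1ccccc1; iodomethane CI
Why: In dianion 2 the 3-oxide, neither conjugated with nor chelated by the formyl group, is the more nucleophilic and is benzylated first (Williamson etherification), after which the remaining chelated 2-phenoxide 3 is methylated in the same flask.

Step 2
Reactants: 4 3-(benzyloxy)-2-methoxybenzaldehyde; 5 malonic acid
Product: 7 (2E)-3-[3-(benzyloxy)-2-methoxyphenyl]prop-2-enoic acid, via arylidenemalonic acid 6 (not isolated)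
Conditions: malonic acid (2 equiv), pyridine, piperidine (cat.), 95 °C; aq. HCl
Reagents that add atoms: malonic acid OC(=O)CC(=O)O
Why: Knoevenagel–Doebner condensation followed by decarboxylation of 6 in hot pyridine should deliver the (E)-cinnamic acid.

Step 3
Reactants: 7 (2E)-3-[3-(benzyloxy)-2-methoxyphenyl]prop-2-enoic acid
Product: 8 3-(3-hydroxy-2-methoxyphenyl)propanoic acid
Conditions: H2 (1 atm), 10% Pd/C, MeOH/EtOAc, rt
Reagents that add atoms: none
Why: Catalytic hydrogenation saturates the cinnamic double bond and hydrogenolyses the benzyl ether in one operation, freeing the phenol that directs the next ring closure.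

Step 4
Reactants: 8 3-(3-hydroxy-2-methoxyphenyl)propanoic acid
Product: 9 5-hydroxy-4-methoxy-2,3-dihydro-1H-inden-1-one
Conditions: polyphosphoric acid, 80 °C
Reagents that add atoms: none
Why: Intramolecular Friedel–Crafts acylation can only take the one free position ortho to the side chain, which is para to the free hydroxyl (the future C7 oxygen) and therefore strongly activated.

Step 5
Reactants: 9 5-hydroxy-4-methoxy-2,3-dihydro-1H-inden-1-one
Product: 10 4-methoxy-5-(triisopropylsilyloxy)-2,3-dihydro-1H-inden-1-one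
Conditions: TIPSCl (1.2 equiv), imidazole (2.5 equiv), DMF, rt
Reagents that add atoms: triisopropylsilyl chloride CC(C)[Si](Cl)(C(C)C)C(C)C
Why: Standard phenol silylation; the TIPS ether is chosen because it should survive the oxidant, aqueous rhodium catalysis, enolate chemistry and Lewis acids that follow.

Step 6
Reactants: 10 4-methoxy-5-(triisopropylsilyloxy)-2,3-dihydro-1H-inden-1-one
Product: 11 4-methoxy-5-(triisopropylsilyloxy)-1H-inden-1-one
Conditions: IBX (2.0 equiv), DMSO/fluorobenzene (1:2), 70 °C; used promptly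
Reagents that add atoms: none
Why: IBX dehydrogenation of a ketone through its enol introduces the C2=C3 double bond, and the donor-substituted indenone is expected to be stable enough to carry forward directly.

Step 7
Reactants: 12 4-bromo-2-methoxyphenol
Product: 13 (4-bromo-2-methoxyphenoxy)triisopropylsilane
Conditions: TIPSCl (1.2 equiv), imidazole (2.5 equiv), DMF, rt
Reagents that add atoms: triisopropylsilyl chloride CC(C)[Si](Cl)(C(C)C)C(C)C
Why: Standard phenol silylation giving the same robust protecting group as on ring A.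

Step 8
Reactants: 13 (4-bromo-2-methoxyphenoxy)triisopropylsilane
Product: 16 [3-methoxy-4-(triisopropylsilyloxy)phenyl]boronic acid, via aryllithium 14 (not isolated), via lithium aryltriisopropoxyborate 15 (not isolated)
Conditions: n-BuLi (1.05 equiv), THF, −78 °C; B(OiPr)3 (1.5 equiv), −78 °C to rt; 1 M HCl to pH 5
Reagents that add atoms: triisopropyl borate CC(C)OB(OC(C)C)OC(C)C; water O
Why: Bromine–lithium exchange, borylation and hydrolysis; the lithium sits para to the silyloxy group, so no O-to-C silyl migration is possible.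

Step 9
Reactants: 11 4-methoxy-5-(triisopropylsilyloxy)-1H-inden-1-one; 16 [3-methoxy-4-(triisopropylsilyloxy)phenyl]boronic acid
Product: 17 (3S)-4-methoxy-3-[3-methoxy-4-(triisopropylsilyloxy)phenyl]-5-(triisopropylsilyloxy)-2,3-dihydro-1H-inden-1-one
Conditions: 16 (2.0 equiv), [Rh(OH)((S)-BINAP)]2 (3 mol % Rh), dioxane/H2O (10:1), 35 °C
Reagents that add atoms: none
Why: Hayashi–Miyaura asymmetric conjugate addition, in which the aryl–rhodium(I) species inserts the indenone C2=C3 bond on the face selected by the chiral bisphosphine, setting C3 (the future C1) as S under base-free conditions that spare the aryl silyl ethers.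

Step 10
Reactants: 17 (3S)-4-methoxy-3-[3-methoxy-4-(triisopropylsilyloxy)phenyl]-5-(triisopropylsilyloxy)-2,3-dihydro-1H-inden-1-one
Product: 19 (2S,3S)-2-(hydroxymethyl)-4-methoxy-3-[3-methoxy-4-(triisopropylsilyloxy)phenyl]-5-(triisopropylsilyloxy)-2,3-dihydro-1H-inden-1-one (2,3-trans), via lithium enolate 18 (not isolated)
Conditions: LiHMDS (1.05 equiv), THF, −78 °C; CH2O (g, from cracked paraformaldehyde, excess), −78 to −40 °C; AcOH, −78 °C
Reagents that add atoms: formaldehyde C=O
Why: The lithium enolate of the only enolisable position undergoes aldol addition to monomeric formaldehyde on the face anti to the C3 aryl group, setting C2 as S (trans), which is also the thermodynamically favoured epimer.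

Step 11
Reactants: 19 (2S,3S)-2-(hydroxymethyl)-4-methoxy-3-[3-methoxy-4-(triisopropylsilyloxy)phenyl]-5-(triisopropylsilyloxy)-2,3-dihydro-1H-inden-1-one
Product: 20 (2S,3S)-2-{[(tert-butyldimethylsilyl)oxy]methyl}-4-methoxy-3-[3-methoxy-4-(triisopropylsilyloxy)phenyl]-5-(triisopropylsilyloxy)-2,3-dihydro-1H-inden-1-one (2,3-trans)
Conditions: TBSCl (1.3 equiv), imidazole (2.5 equiv), CH2Cl2, 0 °C to rt
Reagents that add atoms: tert-butyldimethylsilyl chloride CC(C)(C)[Si](C)(C)Cl
Why: Mild silylation of the primary alcohol protects the β-hydroxy ketone against retro-aldol and dehydration and gives C9 a silyl group distinguishable from the phenolic TIPS ethers.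

Step 12
Reactants: 20 (2S,3S)-2-{[(tert-butyldimethylsilyl)oxy]methyl}-4-methoxy-3-[3-methoxy-4-(triisopropylsilyloxy)phenyl]-5-(triisopropylsilyloxy)-2,3-dihydro-1H-inden-1-one; 21 trimethylsilyldiazomethane
Product: 23 (3S,4S)-3-{[(tert-butyldimethylsilyl)oxy]methyl}-5-methoxy-4-[3-methoxy-4-(triisopropylsilyloxy)phenyl]-6-(triisopropylsilyloxy)-3,4-dihydronaphthalen-2(1H)-one (target locants: C3 ketone, C4 methylene, 1S,2S, trans), via C4-trimethylsilyl ketone 22 (not isolated)
Conditions: TMSCHN2 (2.0 equiv, hexanes), BF3·OEt2 (1.5 equiv), CH2Cl2, −78 to −30 °C; sat. NaHCO3; SiO2, wet CH2Cl2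
Reagents that add atoms: trimethylsilyldiazomethane C[Si](C)(C)C=[N+]=[N-]
Why: BF3 activates the indanone carbonyl (future C3), the diazo carbon of 21 adds to it, and in the resulting diazonium alkoxide the aryl carbon (indanone C7a, future C4a) shifts from the carbonyl carbon to the diazo carbon as N2 leaves, giving α-silyl ketone 22, which loses silicon on work-up. This is the known Lewis-acid-promoted trimethylsilyldiazomethane homologation of aryl ketones (a Tiffeneau–Demjanov-type 1,2-shift), and the bulk of the silyl group in 22 should suppress a second insertion. Ring B is formed by ring expansion, not by cyclisation: the 1,2-shift enlarges the five-membered ring to six while creating C3–C4 and C4–C4a. No stereocentre is created, since C4 ends as CH2, and C1 and C2 take no part, C2 already holding the trans relation to the C1 aryl group that is expected to be favoured. The selectivity needed is migration of the aryl carbon in preference to the secondary alkyl carbon C2, and it is secured by the para silyloxy group (the C7 oxygen), which makes the migrating carbon electron-rich, and by the greater hindrance of the branched C2.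

Step 13
Reactants: 23 (3S,4S)-3-{[(tert-butyldimethylsilyl)oxy]methyl}-5-methoxy-4-[3-methoxy-4-(triisopropylsilyloxy)phenyl]-6-(triisopropylsilyloxy)-3,4-dihydronaphthalen-2(1H)-one
Product: 25 (3S,4S)-3-{[(tert-butyldimethylsilyl)oxy]methyl}-5-methoxy-4-[3-methoxy-4-(triisopropylsilyloxy)phenyl]-6-(triisopropylsilyloxy)-3,4-dihydronaphthalen-2-yl trifluoromethanesulfonate (C3=C4 enol triflate), via potassium enolate 24 (not isolated)
Conditions: KHMDS (1.1 equiv), THF, −78 °C; PhNTf2 (1.2 equiv), −78 to 0 °C; aq. NH4Cl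
Reagents that add atoms: N-phenylbis(trifluoromethanesulfonimide) O=S(=O)(N(c1ccccc1)S(=O)(=O)C(F)(F)F)C(F)(F)F
Why: Deprotonation takes the benzylic C4 methylene, which is far more acidic and less hindered than the C2 methine, and O-sulfonylation of the arene-conjugated enolate gives the C3=C4 enol triflate without touching C2 or provoking β-elimination of the silyloxy group.

Step 14
Reactants: 25 (3S,4S)-3-{[(tert-butyldimethylsilyl)oxy]methyl}-5-methoxy-4-[3-methoxy-4-(triisopropylsilyloxy)phenyl]-6-(triisopropylsilyloxy)-3,4-dihydronaphthalen-2-yl trifluoromethanesulfonate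
Product: 26 [(1S,2S)-8-methoxy-1-[3-methoxy-4-(triisopropylsilyloxy)phenyl]-7-(triisopropylsilyloxy)-3-(trifluoromethanesulfonyloxy)-1,2-dihydronaphthalen-2-yl]methyl acetate
Conditions: Ac2O (3 equiv), Cu(OTf)2 (3 mol %), CH2Cl2, 0 °C to rt
Reagents that add atoms: acetic anhydride CC(=O)OC(C)=O
Why: Lewis-acid-catalysed acylative cleavage converts the unhindered primary alkyl TBS ether directly into the acetate while the less basic, bulkier aryl TIPS ethers and the vinyl triflate stay inert, and placing it before the aldehyde exists avoids acylal formation.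

Step 15
Reactants: 26 [(1S,2S)-8-methoxy-1-[3-methoxy-4-(triisopropylsilyloxy)phenyl]-7-(triisopropylsilyloxy)-3-(trifluoromethanesulfonyloxy)-1,2-dihydronaphthalen-2-yl]methyl acetate
Product: 27 [(1S,2R)-3-formyl-8-methoxy-1-[3-methoxy-4-(triisopropylsilyloxy)phenyl]-7-(triisopropylsilyloxy)-1,2-dihydronaphthalen-2-yl]methyl acetate
Conditions: CO (1 atm), Pd(OAc)2 (5 mol %), dppp (5 mol %), Et3SiH (2 equiv), Et3N (2.5 equiv), DMF, 70 °C
Reagents that add atoms: carbon monoxide [C-]#[O+]
Why: Palladium-catalysed reductive carbonylation of an enol triflate (oxidative addition, CO insertion, hydride transfer from the silane to the acyl-palladium) gives the C3 enal; the descriptor at C2 changes from S to R by CIP priority only.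

Step 16
Reactants: 27 [(1S,2R)-3-formyl-8-methoxy-1-[3-methoxy-4-(triisopropylsilyloxy)phenyl]-7-(triisopropylsilyloxy)-1,2-dihydronaphthalen-2-yl]methyl acetate
Product: 28 [(1S,2R)-3-formyl-7-hydroxy-1-(4-hydroxy-3-methoxyphenyl)-8-methoxy-1,2-dihydronaphthalen-2-yl]methyl acetate (CNP0489020.1)
Conditions: TBAF (2.5 equiv), AcOH (2.5 equiv), THF, 0 °C, under argon
Reagents that add atoms: none
Why: Fluoride cleaves aryl silyl ethers rapidly because phenoxide is a good leaving group, and acetic acid buffering should keep the primary acetate, the enal and the oxidation-prone dihydronaphthalene intact.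

Compound list
1 | 2,3-dihydroxybenzaldehyde | O=Cc1cccc(O)c1O | starting material
2 | disodium 3-formylbenzene-1,2-diolate | [Na+].[Na+].[O-]c1cccc(C=O)c1[O-] | intermediate (not isolated)
3 | sodium 2-(benzyloxy)-6-formylphenolate | [Na+].[O-]c1c(C=O)cccc1OCc1ccccc1 | intermediate (not isolated)
4 | 3-(benzyloxy)-2-methoxybenzaldehyde | COc1c(C=O)cccc1OCc1ccccc1 | intermediate
5 | malonic acid | OC(=O)CC(=O)O | starting material
6 | 2-[3-(benzyloxy)-2-methoxybenzylidene]malonic acid | COc1c(C=C(C(=O)O)C(=O)O)cccc1OCc1ccccc1 | intermediate (not isolated)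
7 | (2E)-3-[3-(benzyloxy)-2-methoxyphenyl]prop-2-enoic acid | COc1c(/C=C/C(=O)O)cccc1OCc1ccccc1 | intermediate
8 | 3-(3-hydroxy-2-methoxyphenyl)propanoic acid | COc1c(CCC(=O)O)cccc1O | intermediate
9 | 5-hydroxy-4-methoxy-2,3-dihydro-1H-inden-1-one | COc1c(O)ccc2c1CCC2=O | intermediate
10 | 4-methoxy-5-(triisopropylsilyloxy)-2,3-dihydro-1H-inden-1-one | COc1c(O[Si](C(C)C)(C(C)C)C(C)C)ccc2c1CCC2=O | intermediate
11 | 4-methoxy-5-(triisopropylsilyloxy)-1H-inden-1-one | COc1c(O[Si](C(C)C)(C(C)C)C(C)C)ccc2c1C=CC2=O | intermediate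
12 | 4-bromo-2-methoxyphenol | COc1cc(Br)ccc1O | starting material
13 | (4-bromo-2-methoxyphenoxy)triisopropylsilane | COc1cc(Br)ccc1O[Si](C(C)C)(C(C)C)C(C)C | intermediate
14 | [3-methoxy-4-(triisopropylsilyloxy)phenyl]lithium | COc1cc([Li])ccc1O[Si](C(C)C)(C(C)C)C(C)C | intermediate (not isolated)
15 | lithium triisopropoxy[3-methoxy-4-(triisopropylsilyloxy)phenyl]borate | [Li+].COc1cc([B-](OC(C)C)(OC(C)C)OC(C)C)ccc1O[Si](C(C)C)(C(C)C)C(C)C | intermediate (not isolated)
16 | [3-methoxy-4-(triisopropylsilyloxy)phenyl]boronic acid | COc1cc(B(O)O)ccc1O[Si](C(C)C)(C(C)C)C(C)C | intermediate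
17 | (3S)-4-methoxy-3-[3-methoxy-4-(triisopropylsilyloxy)phenyl]-5-(triisopropylsilyloxy)-2,3-dihydro-1H-inden-1-one | COc1cc([C@H]2c3c(ccc(O[Si](C(C)C)(C(C)C)C(C)C)c3OC)C(=O)C2)ccc1O[Si](C(C)C)(C(C)C)C(C)C | intermediate
18 | lithium (1S)-7-methoxy-1-[3-methoxy-4-(triisopropylsilyloxy)phenyl]-6-(triisopropylsilyloxy)-1H-inden-3-olate | COc1cc([C@H]2c3c(ccc(O[Si](C(C)C)(C(C)C)C(C)C)c3OC)C([O-])=C2)ccc1O[Si](C(C)C)(C(C)C)C(C)C.[Li+] | intermediate (not isolated)
19 | (2S,3S)-2-(hydroxymethyl)-4-methoxy-3-[3-methoxy-4-(triisopropylsilyloxy)phenyl]-5-(triisopropylsilyloxy)-2,3-dihydro-1H-inden-1-one | COc1cc([C@H]2c3c(ccc(O[Si](C(C)C)(C(C)C)C(C)C)c3OC)C(=O)[C@@H]2CO)ccc1O[Si](C(C)C)(C(C)C)C(C)C | intermediate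
20 | (2S,3S)-2-{[(tert-butyldimethylsilyl)oxy]methyl}-4-methoxy-3-[3-methoxy-4-(triisopropylsilyloxy)phenyl]-5-(triisopropylsilyloxy)-2,3-dihydro-1H-inden-1-one | COc1cc([C@H]2c3c(ccc(O[Si](C(C)C)(C(C)C)C(C)C)c3OC)C(=O)[C@@H]2CO[Si](C)(C)C(C)(C)C)ccc1O[Si](C(C)C)(C(C)C)C(C)C | intermediate (key-step precursor)
21 | trimethylsilyldiazomethane | C[Si](C)(C)C=[N+]=[N-] | starting material
22 | (3S,4S)-3-{[(tert-butyldimethylsilyl)oxy]methyl}-5-methoxy-4-[3-methoxy-4-(triisopropylsilyloxy)phenyl]-6-(triisopropylsilyloxy)-1-(trimethylsilyl)-3,4-dihydronaphthalen-2(1H)-one (silyl-bearing carbon unassigned) | COc1cc([C@H]2c3c(ccc(O[Si](C(C)C)(C(C)C)C(C)C)c3OC)C([Si](C)(C)C)C(=O)[C@@H]2CO[Si](C)(C)C(C)(C)C)ccc1O[Si](C(C)C)(C(C)C)C(C)C | intermediate (not isolated)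
23 | (3S,4S)-3-{[(tert-butyldimethylsilyl)oxy]methyl}-5-methoxy-4-[3-methoxy-4-(triisopropylsilyloxy)phenyl]-6-(triisopropylsilyloxy)-3,4-dihydronaphthalen-2(1H)-one | COc1cc([C@H]2c3c(ccc(O[Si](C(C)C)(C(C)C)C(C)C)c3OC)CC(=O)[C@@H]2CO[Si](C)(C)C(C)(C)C)ccc1O[Si](C(C)C)(C(C)C)C(C)C | intermediate (key-step product)
24 | potassium (3S,4S)-3-{[(tert-butyldimethylsilyl)oxy]methyl}-5-methoxy-4-[3-methoxy-4-(triisopropylsilyloxy)phenyl]-6-(triisopropylsilyloxy)-3,4-dihydronaphthalen-2-olate | COc1cc([C@H]2c3c(ccc(O[Si](C(C)C)(C(C)C)C(C)C)c3OC)C=C([O-])[C@@H]2CO[Si](C)(C)C(C)(C)C)ccc1O[Si](C(C)C)(C(C)C)C(C)C.[K+] | intermediate (not isolated)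
25 | (3S,4S)-3-{[(tert-butyldimethylsilyl)oxy]methyl}-5-methoxy-4-[3-methoxy-4-(triisopropylsilyloxy)phenyl]-6-(triisopropylsilyloxy)-3,4-dihydronaphthalen-2-yl trifluoromethanesulfonate | COc1cc([C@H]2c3c(ccc(O[Si](C(C)C)(C(C)C)C(C)C)c3OC)C=C(OS(=O)(=O)C(F)(F)F)[C@@H]2CO[Si](C)(C)C(C)(C)C)ccc1O[Si](C(C)C)(C(C)C)C(C)C | intermediate
26 | [(1S,2S)-8-methoxy-1-[3-methoxy-4-(triisopropylsilyloxy)phenyl]-7-(triisopropylsilyloxy)-3-(trifluoromethanesulfonyloxy)-1,2-dihydronaphthalen-2-yl]methyl acetate | COc1cc([C@H]2c3c(ccc(O[Si](C(C)C)(C(C)C)C(C)C)c3OC)C=C(OS(=O)(=O)C(F)(F)F)[C@@H]2COC(C)=O)ccc1O[Si](C(C)C)(C(C)C)C(C)C | intermediate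
27 | [(1S,2R)-3-formyl-8-methoxy-1-[3-methoxy-4-(triisopropylsilyloxy)phenyl]-7-(triisopropylsilyloxy)-1,2-dihydronaphthalen-2-yl]methyl acetate | COc1cc([C@H]2c3c(ccc(O[Si](C(C)C)(C(C)C)C(C)C)c3OC)C=C(C=O)[C@@H]2COC(C)=O)ccc1O[Si](C(C)C)(C(C)C)C(C)C | intermediate
28 | [(1S,2R)-3-formyl-7-hydroxy-1-(4-hydroxy-3-methoxyphenyl)-8-methoxy-1,2-dihydronaphthalen-2-yl]methyl acetate | COc1cc([C@H]2c3c(ccc(O)c3OC)C=C(C=O)[C@@H]2COC(C)=O)ccc1O | target

Total step count: 16. Longest linear sequence: 14 steps (steps 1–6 and 9–16); steps 7–8 form the two-step side branch to boronic acid 16.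

Steps most likely to fail

Step 12. The alkyl carbon C2 may migrate in competition with the aryl carbon, the diazo adduct may collapse to an epoxide, or the Lewis acid may erode the silyl ethers. The fallback sets out from 20: Wittig methylenation of the ketone (Ph3P=CH2, THF, 0 °C) would give the 1-methylideneindane F1. Oxidative rearrangement of F1 with [hydroxy(tosyloxy)iodo]benzene in 95% methanol, in which the aryl group shifts to the iodine-bearing terminal carbon through a phenonium-type transition state and the resulting oxocarbenium ion is hydrolysed, should return to the route at 23 without any diazo chemistry.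

Step 9. Insertion beside the C4 methoxy group may be slow, allowing protodeboronation of 16 and oligomerisation of the indenone, or facial discrimination may be insufficient. The fallback sets out from 11 and 16: a palladium(II)-catalysed oxidative Heck reaction (Pd(OAc)2, 2,2'-bipyridine, O2, DMSO) would give the achiral 3-arylindenone F2. The stereocentre would then be set by hydride delivery in a copper hydride-catalysed asymmetric conjugate reduction (Cu(OAc)2, DTBM-SEGPHOS of the enantiomer giving 3S, polymethylhydrosiloxane, t-BuOH, toluene), which comes back to the route at 17.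

Step 10. Capture of the enolate by gaseous formaldehyde may be incomplete, a second hydroxymethylation may follow, or the aldol product may dehydrate to the α-methylene ketone. The fallback sets out from 17: the lithium enolate would be alkylated with benzyl chloromethyl ether (LiHMDS, THF, −78 °C), anti to the aryl group, to give the trans benzyloxymethyl ketone F3. Hydrogenolysis of F3 (H2, Pd(OH)2/C, EtOAc, rt, stopped before the aryl ketone is reduced) would come back to the route at 19.

Further compounds
F1 | step 12 | tert-butyl{[(2R,3S)-4-methoxy-3-[3-methoxy-4-(triisopropylsilyloxy)phenyl]-1-methylidene-5-(triisopropylsilyloxy)-2,3-dihydro-1H-inden-2-yl]methoxy}dimethylsilane (same trans geometry as 20) | COc1cc([C@H]2c3c(ccc(O[Si](C(C)C)(C(C)C)C(C)C)c3OC)C(=C)[C@@H]2CO[Si](C)(C)C(C)(C)C)ccc1O[Si](C(C)C)(C(C)C)C(C)C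
F2 | step 9 | 4-methoxy-3-[3-methoxy-4-(triisopropylsilyloxy)phenyl]-5-(triisopropylsilyloxy)-1H-inden-1-one | COc1cc(C2=CC(=O)c3ccc(O[Si](C(C)C)(C(C)C)C(C)C)c(OC)c32)ccc1O[Si](C(C)C)(C(C)C)C(C)C
F3 | step 10 | (2S,3S)-2-[(benzyloxy)methyl]-4-methoxy-3-[3-methoxy-4-(triisopropylsilyloxy)phenyl]-5-(triisopropylsilyloxy)-2,3-dihydro-1H-inden-1-one | COc1cc([C@H]2c3c(ccc(O[Si](C(C)C)(C(C)C)C(C)C)c3OC)C(=O)[C@@H]2COCc2ccccc2)ccc1O[Si](C(C)C)(C(C)C)C(C)C
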